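The route rests on cutting the C1''–C2'' bond of the lavandulyl chain. C1'' is the benzylic CH2 on C8 of ring A, flanked by the oxygens on C7 and C8a, so it can be released as the exocyclic carbon of an ortho-quinone methide. C2'' is the α-carbon of an aldehyde whose carbonyl carbon later becomes the isopropenyl carbon C3''. In one operation an enamine-catalysed Michael addition/hemiacetalisation forms C1''–C2'', sets the 2''R centre and stores the epimerisable aldehyde as a chroman-2-ol. The precursor is the 2-(tosylmethyl)phenol of 5-methoxyresorcinol with its second hydroxyl as a MOM ether, used with 5-methylhex-4-enal. C2 is set late by [RhCl(C2H4)2]2/diene-catalysed arylation of a chromone.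

Key step: step 5

Remark: one of the two equivalent phenols of the sulfone is carried as a MOM ether (compound 6); the skeleton and the bond formed are unchanged, the quinone methide loses its acidic hydroxyl, and a MOM group is needed on that ring A oxygen later anyway.

Remark: the (1S,4S) diene in step 13 is chosen by transferring the facial preference known for 2-cyclohexenone to the chromone; the step must deliver the aryl group to the Re face of C2, and the antipodal ligand would be taken if the sense did not transfer.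

**Route**

Step 1
Reactants: 1 2,4,6-trihydroxybenzaldehyde
Product: 2 2,6-dihydroxy-4-methoxybenzaldehyde
Conditions: MeI (1.0 equiv), KHCO3 (1.1 equiv), DMF, rt
Reagents that add atoms: iodomethane, CI
Why: Williamson O-methylation with limiting MeI and a bicarbonate base should select the 4-hydroxyl, which is the most acidic (para to the formyl group) and the only one that cannot chelate the carbonyl.

Step 2
Reactants: 2 2,6-dihydroxy-4-methoxybenzaldehyde
Product: 3 2-hydroxy-4-methoxy-6-(methoxymethoxy)benzaldehyde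
Conditions: MOMCl (1.1 equiv), iPr2NEt, CH2Cl2, 0 °C to rt
Reagents that add atoms: chloromethyl methyl ether, COCCl
Why: O-alkylation to the MOM acetal ether should stop at the mono-ether because, once one ortho hydroxyl is capped, the other is locked in a hydrogen bond to the formyl oxygen and is a poor nucleophile under amine base.

Step 3
Reactants: 3 2-hydroxy-4-methoxy-6-(methoxymethoxy)benzaldehyde; 4 sodium p-toluenesulfinate
Product: 6 5-methoxy-3-(methoxymethoxy)-2-[(4-methylphenyl)sulfonylmethyl]phenol, via benzylic alcohol 5 (not isolated)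
Conditions: NaBH4, THF/EtOH, 0 °C; acetone quench; then 4 (3 equiv), AcOH/H2O, rt
Reagents that add atoms: none
Why: NaBH4 reduction followed by acid-promoted SN1-type benzylic substitution, in which the stabilised ortho-hydroxy/para-methoxy benzylic cation from 5 is captured at sulfur by the sulfinate, is the standard entry to 2-(sulfonylmethyl)phenols; destroying the hydride before acidification prevents over-reduction to the methylarene, and acetic acid leaves the MOM ether intact.

Step 4
Reactants: 7 2-methylbut-3-en-2-ol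
Product: 9 5-methylhex-4-enal, via allyl vinyl ether 8 (not isolated)
Conditions: ethyl vinyl ether (excess), Hg(OAc)2 (cat.), sealed tube, 35 °C then 120 °C
Reagents that add atoms: ethyl vinyl ether, C=COCC
Why: Hg(OAc)2-catalysed vinyl ether exchange gives the tertiary allyl vinyl ether 8, which undergoes the aliphatic Claisen [3,3] rearrangement on heating to give the γ,δ-unsaturated aldehyde; no stereocentre is involved.

Step 5
Reactants: 6 5-methoxy-3-(methoxymethoxy)-2-[(4-methylphenyl)sulfonylmethyl]phenol; 9 5-methylhex-4-enal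
Product: 13 (3R)-7-methoxy-5-(methoxymethoxy)-3-(3-methylbut-2-enyl)chroman-2-ol (anomeric mixture at C2), via quinone methide 10 (not isolated), via enamine 11 (not isolated), via hydroxy aldehyde 12 (not isolated)
Conditions: (S)-2-[diphenyl(trimethylsilyloxy)methyl]pyrrolidine (20 mol%), 9 (2.5 equiv), sat. aq NaHCO3, CH2Cl2, 0 °C to rt
Reagents that add atoms: none
Why: NaHCO3 deprotonates the phenol of 6 and E1cB loss of p-toluenesulfinate releases quinone methide 10, whose exocyclic CH2 is attacked by the β-carbon of E-enamine 11; hydrolysis of the resulting iminium returns the catalyst and gives hydroxy aldehyde 12, which closes to lactol 13. The closest known reaction type is the aminocatalytic asymmetric formal [4+2] (Michael addition/hemiacetalisation) of aldehydes with ortho-quinone methides released from 2-(sulfonylmethyl)phenols, which gives 3-substituted chroman-2-ols. The single ring formed, the oxygen ring of the chromanol, closes by 6-exo-trig attack of the phenolic oxygen on the aldehyde carbon. The C3 centre (the future C2'') is set by the catalyst: its diphenyl(trimethylsilyloxy)methyl group blocks one face of the enamine, so 10 is taken up on the open Si face of the β-carbon, which corresponds to R, while the anomeric centre is left as a mixture because it is destroyed in step 6. The step needs the enamine to win the quinone methide against oligomerisation, against attack by phenoxide and against reversible N-attack by the catalyst; slow release of 10 across the two-phase medium, excess 9 and the MOM ether, which removes the acidic second hydroxyl and keeps 10 a neutral and reactive acceptor, are there to secure this. Lactol closure then keeps the α-branched aldehyde out of enamine equilibria and so protects the new centre from epimerisation.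

Step 6
Reactants: 13 (3R)-7-methoxy-5-(methoxymethoxy)-3-(3-methylbut-2-enyl)chroman-2-ol
Product: 14 (3R)-3-[[2-hydroxy-4-methoxy-6-(methoxymethoxy)phenyl]methyl]-6-methylhept-5-en-2-ol (both C2 epimers)
Conditions: MeMgBr (3.5 equiv), THF, 0 °C to rt; aq NH4Cl
Reagents that add atoms: methylmagnesium bromide, C[Mg]Br
Why: Grignard addition, in which the first equivalent deprotonates the lactol so that it opens to the bromomagnesium phenoxide (ArOMgBr) of aldehyde 12 and a second equivalent adds to the aldehyde faster than it enolises it, so the C3 centre is kept and the new carbinol centre, formed as a mixture, is removed in step 8.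

Step 7
Reactants: 14 (3R)-3-[[2-hydroxy-4-methoxy-6-(methoxymethoxy)phenyl]methyl]-6-methylhept-5-en-2-ol
Product: 15 (3R)-3-[[4-methoxy-2,6-bis(methoxymethoxy)phenyl]methyl]-6-methylhept-5-en-2-ol (both C2 epimers)
Conditions: MOMCl (1.2 equiv), K2CO3, acetone, rt
Reagents that add atoms: chloromethyl methyl ether, COCCl
Why: Williamson-type MOM ether formation under K2CO3 is selective for the phenoxide over the neutral secondary alcohol and gives an arene whose two remaining ring C–H positions are equivalent.

Step 8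
Reactants: 15 (3R)-3-[[4-methoxy-2,6-bis(methoxymethoxy)phenyl]methyl]-6-methylhept-5-en-2-ol
Product: 16 (3R)-3-[[4-methoxy-2,6-bis(methoxymethoxy)phenyl]methyl]-6-methylhept-5-en-2-one
Conditions: Dess–Martin periodinane, NaHCO3, CH2Cl2, 0 °C to rt
Reagents that add atoms: none
Why: Dess–Martin oxidation under bicarbonate buffer converges both carbinol epimers on one methyl ketone under non-basic conditions that should not epimerise the adjacent C3 centre.

Step 9
Reactants: 16 (3R)-3-[[4-methoxy-2,6-bis(methoxymethoxy)phenyl]methyl]-6-methylhept-5-en-2-one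
Product: 17 5-methoxy-1,3-bis(methoxymethoxy)-2-[(2R)-5-methyl-2-(prop-1-en-2-yl)hex-4-enyl]benzene
Conditions: Cp2TiMe2 (2.5 equiv), toluene/THF, 65 °C, dark
Reagents that add atoms: dimethyltitanocene (Cp2TiMe2), [CH3-].[CH3-].[Ti+4].c1cc[cH-]c1.c1cc[cH-]c1
Why: Petasis methylenation through the non-basic Cp2Ti=CH2 converts the enolisable α-branched ketone into the 1,1-disubstituted alkene without touching the neighbouring stereocentre, completing the (2R)-lavandulyl group.

Step 10
Reactants: 17 5-methoxy-1,3-bis(methoxymethoxy)-2-[(2R)-5-methyl-2-(prop-1-en-2-yl)hex-4-enyl]benzene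
Product: 19 1-[6-methoxy-2,4-bis(methoxymethoxy)-3-[(2R)-5-methyl-2-(prop-1-en-2-yl)hex-4-enyl]phenyl]ethanone, via aryllithium 18 (not isolated)
Conditions: n-BuLi (1.2 equiv), TMEDA, THF, 0 °C; then MeC(O)N(OMe)Me, −78 °C to rt; aq NH4Cl
Reagents that add atoms: N-methoxy-N-methylacetamide, CC(=O)N(C)OC
Why: Directed ortho-metalation removes the ring proton between the MOM ether and the methoxy group, the two such sites being equivalent in the symmetric arene, and Weinreb amide acylation, whose chelated tetrahedral adduct blocks over-addition, installs the acetyl group at the only possible position.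

Step 11
Reactants: 19 1-[6-methoxy-2,4-bis(methoxymethoxy)-3-[(2R)-5-methyl-2-(prop-1-en-2-yl)hex-4-enyl]phenyl]ethanone
Product: 20 1-[2-hydroxy-6-methoxy-4-(methoxymethoxy)-3-[(2R)-5-methyl-2-(prop-1-en-2-yl)hex-4-enyl]phenyl]ethanone
Conditions: HCl (0.2 M) in MeOH, 0 °C to rt, stopped at mono-cleavage
Reagents that add atoms: none
Why: Acid-catalysed acetal methanolysis is expected to select the MOM ether ortho to the acetyl group, which is twisted between two substituents and whose cleavage is assisted by the neighbouring carbonyl and rewarded by the chelated phenol, while the other MOM ether needs more forcing acid.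

Step 12
Reactants: 20 1-[2-hydroxy-6-methoxy-4-(methoxymethoxy)-3-[(2R)-5-methyl-2-(prop-1-en-2-yl)hex-4-enyl]phenyl]ethanone
Product: 22 5-methoxy-7-(methoxymethoxy)-8-[(2R)-5-methyl-2-(prop-1-en-2-yl)hex-4-enyl]chromen-4-one, via enaminone 21 (not isolated)
Conditions: DMF-DMA (3 equiv), toluene, 90 °C; then AcOH, 50 °C
Reagents that add atoms: N,N-dimethylformamide dimethyl acetal, COC(OC)N(C)C
Why: Condensation of the methyl ketone with DMF-DMA gives enaminone 21, and mild acid triggers 6-endo conjugate addition of the chelated phenol and loss of dimethylamine (the standard enaminone chromone synthesis), closing ring C at the only hydroxyl next to the acyl group.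

Step 13
Reactants: 22 5-methoxy-7-(methoxymethoxy)-8-[(2R)-5-methyl-2-(prop-1-en-2-yl)hex-4-enyl]chromen-4-one; 23 4-(methoxymethoxy)phenylboronic acid
Product: 24 (2S)-5-methoxy-7-(methoxymethoxy)-2-[4-(methoxymethoxy)phenyl]-8-[(2R)-5-methyl-2-(prop-1-en-2-yl)hex-4-enyl]chroman-4-one
Conditions: [RhCl(C2H4)2]2 (2.5 mol%), (1S,4S)-2,5-diphenylbicyclo[2.2.2]octa-2,5-diene (5.5 mol%), 23 (2 equiv), aq K3PO4, toluene, 40 °C
Reagents that add atoms: none
Why: [RhCl(C2H4)2]2/chiral diene-catalysed asymmetric 1,4-addition of an arylboronic acid to a chromone (Hayashi–Miyaura type) transfers the aryl group from an aryl–Rh intermediate to C2, with the ligand, not the remote C2'' centre, controlling the face so that Re-face delivery gives 2S, and the unactivated lavandulyl alkenes do not insert.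

Step 14
Reactants: 24 (2S)-5-methoxy-7-(methoxymethoxy)-2-[4-(methoxymethoxy)phenyl]-8-[(2R)-5-methyl-2-(prop-1-en-2-yl)hex-4-enyl]chroman-4-one
Product: 25 kushenol U, (2S)-7-hydroxy-2-(4-hydroxyphenyl)-5-methoxy-8-[(2R)-5-methyl-2-(prop-1-en-2-yl)hex-4-enyl]chroman-4-one
Conditions: 3 M aq HCl/MeOH (1:4), 40 °C
Reagents that add atoms: none
Why: Acid-catalysed acetal methanolysis removes both MOM ethers under the mild conditions commonly used for prenylated flavanones, which should leave the two alkenes and the C2 and C2'' centres untouched.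

**Compound list**

1 | 2,4,6-trihydroxybenzaldehyde | O=Cc1c(O)cc(O)cc1O | starting material
2 | 2,6-dihydroxy-4-methoxybenzaldehyde | O=Cc1c(O)cc(OC)cc1O | intermediate
3 | 2-hydroxy-4-methoxy-6-(methoxymethoxy)benzaldehyde | O=Cc1c(O)cc(OC)cc1OCOC | intermediate
4 | sodium p-toluenesulfinate | Cc1ccc(S(=O)[O-])cc1.[Na+] | starting material
5 | 2-(hydroxymethyl)-5-methoxy-3-(methoxymethoxy)phenol | OCc1c(O)cc(OC)cc1OCOC | intermediate
6 | 5-methoxy-3-(methoxymethoxy)-2-[(4-methylphenyl)sulfonylmethyl]phenol | COCOc1cc(OC)cc(O)c1CS(=O)(=O)c1ccc(C)cc1 | intermediate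
7 | 2-methylbut-3-en-2-ol | C=CC(C)(C)O | starting material
8 | 3-(ethenyloxy)-3-methylbut-1-ene | C=COC(C)(C)C=C | intermediate
9 | 5-methylhex-4-enal | CC(C)=CCCC=O | intermediate
10 | 3-methoxy-5-(methoxymethoxy)-6-methylidenecyclohexa-2,4-dien-1-one | C=C1C(=O)C=C(OC)C=C1OCOC | intermediate
11 | (S)-2-[diphenyl(trimethylsilyloxy)methyl]-1-[(1E)-5-methylhexa-1,4-dienyl]pyrrolidine | CC(C)=CC/C=C/N1CCC[C@H]1C(c1ccccc1)(c1ccccc1)O[Si](C)(C)C | intermediate
12 | (2R)-2-[[2-hydroxy-4-methoxy-6-(methoxymethoxy)phenyl]methyl]-5-methylhex-4-enal | O=C[C@H](CC=C(C)C)Cc1c(O)cc(OC)cc1OCOC | intermediate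
13 | (3R)-7-methoxy-5-(methoxymethoxy)-3-(3-methylbut-2-enyl)chroman-2-ol (anomeric mixture) | OC1[C@H](CC=C(C)C)Cc2c(OCOC)cc(OC)cc2O1 | intermediate
14 | (3R)-3-[[2-hydroxy-4-methoxy-6-(methoxymethoxy)phenyl]methyl]-6-methylhept-5-en-2-ol (both C2 epimers) | CC(O)[C@H](CC=C(C)C)Cc1c(O)cc(OC)cc1OCOC | intermediate
15 | (3R)-3-[[4-methoxy-2,6-bis(methoxymethoxy)phenyl]methyl]-6-methylhept-5-en-2-ol (both C2 epimers) | CC(O)[C@H](CC=C(C)C)Cc1c(OCOC)cc(OC)cc1OCOC | intermediate
16 | (3R)-3-[[4-methoxy-2,6-bis(methoxymethoxy)phenyl]methyl]-6-methylhept-5-en-2-one | CC(=O)[C@H](CC=C(C)C)Cc1c(OCOC)cc(OC)cc1OCOC | intermediate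
17 | 5-methoxy-1,3-bis(methoxymethoxy)-2-[(2R)-5-methyl-2-(prop-1-en-2-yl)hex-4-enyl]benzene | C=C(C)[C@H](CC=C(C)C)Cc1c(OCOC)cc(OC)cc1OCOC | intermediate
18 | [6-methoxy-2,4-bis(methoxymethoxy)-3-[(2R)-5-methyl-2-(prop-1-en-2-yl)hex-4-enyl]phenyl]lithium | C=C(C)[C@H](CC=C(C)C)Cc1c(OCOC)cc(OC)c([Li])c1OCOC | intermediate
19 | 1-[6-methoxy-2,4-bis(methoxymethoxy)-3-[(2R)-5-methyl-2-(prop-1-en-2-yl)hex-4-enyl]phenyl]ethanone | C=C(C)[C@H](CC=C(C)C)Cc1c(OCOC)cc(OC)c(C(C)=O)c1OCOC | intermediate
20 | 1-[2-hydroxy-6-methoxy-4-(methoxymethoxy)-3-[(2R)-5-methyl-2-(prop-1-en-2-yl)hex-4-enyl]phenyl]ethanone | C=C(C)[C@H](CC=C(C)C)Cc1c(OCOC)cc(OC)c(C(C)=O)c1O | intermediate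
21 | (2E)-3-(dimethylamino)-1-[2-hydroxy-6-methoxy-4-(methoxymethoxy)-3-[(2R)-5-methyl-2-(prop-1-en-2-yl)hex-4-enyl]phenyl]prop-2-en-1-one | C=C(C)[C@H](CC=C(C)C)Cc1c(OCOC)cc(OC)c(C(=O)/C=C/N(C)C)c1O | intermediate
22 | 5-methoxy-7-(methoxymethoxy)-8-[(2R)-5-methyl-2-(prop-1-en-2-yl)hex-4-enyl]chromen-4-one | C=C(C)[C@H](CC=C(C)C)Cc1c(OCOC)cc(OC)c2c1OC=CC2=O | intermediate
23 | 4-(methoxymethoxy)phenylboronic acid | COCOc1ccc(B(O)O)cc1 | starting material
24 | (2S)-5-methoxy-7-(methoxymethoxy)-2-[4-(methoxymethoxy)phenyl]-8-[(2R)-5-methyl-2-(prop-1-en-2-yl)hex-4-enyl]chroman-4-one | C=C(C)[C@H](CC=C(C)C)Cc1c(OCOC)cc(OC)c2c1O[C@H](c1ccc(OCOC)cc1)CC2=O | intermediate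
25 | kushenol U, (2S)-7-hydroxy-2-(4-hydroxyphenyl)-5-methoxy-8-[(2R)-5-methyl-2-(prop-1-en-2-yl)hex-4-enyl]chroman-4-one | C=C(C)[C@H](CC=C(C)C)Cc1c(O)cc(OC)c2c1O[C@H](c1ccc(O)cc1)CC2=O | target

**Summary**

Total step count: 14. Longest linear sequence: 13 steps (steps 1–3 and 5–14); step 4 is the side branch to aldehyde 9.

Steps most likely to fail:

1. Step 5. The quinone methide may oligomerise before the enamine captures it, the enamine may show poor facial selectivity, or the α-centre may epimerise before the lactol is secured. The fallback is an auxiliary-controlled alkylation that sets out from 3 and returns at 16. Compound 3 is capped with MOMCl/NaH in DMF to give 4-methoxy-2,6-bis(methoxymethoxy)benzaldehyde F1. Horner–Wadsworth–Emmons reaction with diethyl [2-[(4R)-4-benzyl-2-oxo-1,3-oxazolidin-3-yl]-2-oxoethyl]phosphonate (LiCl, iPr2NEt, MeCN) gives (4R)-4-benzyl-3-[(2E)-3-[4-methoxy-2,6-bis(methoxymethoxy)phenyl]prop-2-enoyl]-1,3-oxazolidin-2-one F2. Hydrogenation (H2, Pd/C, EtOAc) gives (4R)-4-benzyl-3-[3-[4-methoxy-2,6-bis(methoxymethoxy)phenyl]propanoyl]-1,3-oxazolidin-2-one F3. Evans alkylation (NaN(SiMe3)2, THF, −78 °C; 1-bromo-3-methylbut-2-ene), on the face of the chelated Z-enolate opposite the benzyl group, gives (4R)-4-benzyl-3-[(2R)-2-[[4-methoxy-2,6-bis(methoxymethoxy)phenyl]methyl]-5-methylhex-4-enoyl]-1,3-oxazolidin-2-one F4. Transamination (MeNHOMe·HCl, AlMe3, CH2Cl2) gives (2R)-N-methoxy-2-[[4-methoxy-2,6-bis(methoxymethoxy)phenyl]methyl]-N,5-dimethylhex-4-enamide F5, and MeMgBr in THF at 0 °C converts it into ketone 16.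

2. Step 13. Aryl transfer to the electron-rich 5-methoxychromone may be sluggish, base may open the pyranone ring, or facial selectivity at C2 may be poor. The fallback is the chalcone route, setting out from 20 and returning at 24. Claisen–Schmidt condensation of 20 with 4-(methoxymethoxy)benzaldehyde (KOH, EtOH, rt) gives (2E)-1-[2-hydroxy-6-methoxy-4-(methoxymethoxy)-3-[(2R)-5-methyl-2-(prop-1-en-2-yl)hex-4-enyl]phenyl]-3-[4-(methoxymethoxy)phenyl]prop-2-en-1-one F6. Oxa-Michael ring closure (NaOAc, EtOH, reflux) gives 24 together with its C2 epimer, (2R)-5-methoxy-7-(methoxymethoxy)-2-[4-(methoxymethoxy)phenyl]-8-[(2R)-5-methyl-2-(prop-1-en-2-yl)hex-4-enyl]chroman-4-one F7. The two are diastereomers and should be separable by chromatography; F7 would be re-equilibrated under the same conditions.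

3. Step 11. Both MOM ethers may be lost, or the two may be poorly discriminated. The fallback is exhaustive cleavage followed by selective re-protection, setting out from 19 and returning at 20. Both ethers are removed (HCl, MeOH, 40 °C) to give 1-[2,4-dihydroxy-6-methoxy-3-[(2R)-5-methyl-2-(prop-1-en-2-yl)hex-4-enyl]phenyl]ethanone F8, and MOMCl/K2CO3 in acetone at rt caps only the hydroxyl that is not chelated to the acetyl group, giving 20.

**Further compounds**

F1 | step 5 | 4-methoxy-2,6-bis(methoxymethoxy)benzaldehyde | O=Cc1c(OCOC)cc(OC)cc1OCOC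
F2 | step 5 | (4R)-4-benzyl-3-[(2E)-3-[4-methoxy-2,6-bis(methoxymethoxy)phenyl]prop-2-enoyl]-1,3-oxazolidin-2-one | O=C(/C=C/c1c(OCOC)cc(OC)cc1OCOC)N1C(=O)OC[C@H]1Cc1ccccc1
F3 | step 5 | (4R)-4-benzyl-3-[3-[4-methoxy-2,6-bis(methoxymethoxy)phenyl]propanoyl]-1,3-oxazolidin-2-one | O=C(CCc1c(OCOC)cc(OC)cc1OCOC)N1C(=O)OC[C@H]1Cc1ccccc1
F4 | step 5 | (4R)-4-benzyl-3-[(2R)-2-[[4-methoxy-2,6-bis(methoxymethoxy)phenyl]methyl]-5-methylhex-4-enoyl]-1,3-oxazolidin-2-one | O=C([C@H](CC=C(C)C)Cc1c(OCOC)cc(OC)cc1OCOC)N1C(=O)OC[C@H]1Cc1ccccc1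
F5 | step 5 | (2R)-N-methoxy-2-[[4-methoxy-2,6-bis(methoxymethoxy)phenyl]methyl]-N,5-dimethylhex-4-enamide | CON(C)C(=O)[C@H](CC=C(C)C)Cc1c(OCOC)cc(OC)cc1OCOC
F6 | step 13 | (2E)-1-[2-hydroxy-6-methoxy-4-(methoxymethoxy)-3-[(2R)-5-methyl-2-(prop-1-en-2-yl)hex-4-enyl]phenyl]-3-[4-(methoxymethoxy)phenyl]prop-2-en-1-one | C=C(C)[C@H](CC=C(C)C)Cc1c(OCOC)cc(OC)c(C(=O)/C=C/c2ccc(OCOC)cc2)c1O
F7 | step 13 | (2R)-5-methoxy-7-(methoxymethoxy)-2-[4-(methoxymethoxy)phenyl]-8-[(2R)-5-methyl-2-(prop-1-en-2-yl)hex-4-enyl]chroman-4-one | C=C(C)[C@H](CC=C(C)C)Cc1c(OCOC)cc(OC)c2c1O[C@@H](c1ccc(OCOC)cc1)CC2=O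
F8 | step 11 | 1-[2,4-dihydroxy-6-methoxy-3-[(2R)-5-methyl-2-(prop-1-en-2-yl)hex-4-enyl]phenyl]ethanone | C=C(C)[C@H](CC=C(C)C)Cc1c(O)cc(OC)c(C(C)=O)c1O
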